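Late on, substrate stops falling: at 30.0 min, Tuesday's run shows 54% left. The reagent charged there is twice the substrate lost, so, as a reading, each substrate lost takes about two reagents, the first making mono adduct and the second carrying it further.

| flask | substrate | reagent | remark | time |
|---|---|---|---|---|
| Thursday's | 0.12 M | 0.90 equiv | run made earlier |  |
| Tuesday's | 0.50 M | 0.90 equiv | run made earlier |  |
| Wednesday's | 0.25 M | 1.4 equiv | run made earlier |  |
| flask | 0.25 M | 0.900 equiv |  | 30 min |

- Thursday's (time / min: mono adduct / %, substrate / %): 0.500: 11, 97; 1.50: 11, 82; 4.00: 16, 72; 12.0: 9, 59; 30.0: 3, 53
- Tuesday's (time / min: mono adduct / %, substrate / %): 0.500: 14, 78; 1.50: 15, 61; 4.00: 12, 50; 12.0: 9, 56; 30.0: 1, 54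
- Wednesday's (time / min: mono adduct / %, substrate / %): 0.500: 13, 81; 1.50: 16, 60; 4.00: 17, 42; 12.0: 6, 30; 30.0: 2, 27

(readings scatter by 2 percentage points)

- the numbers in the tables scatter by 2 percentage points (one standard deviation)

- time, not beyond 30 min, at which the flask holds most mono adduct
- the amount of mono adduct, in percent of the substrate charged, at that time

For this flask I compare two amounts. One is its charge of reagent, the limiting reagent: 0.900 equiv. The other is 0.515 equivalents, the mean over the top readings of Thursday's and Tuesday's runs of the peak cost, twice the substrate lost less the mono adduct standing.

My own reckoning: the flask's charge is more than that cost, by a factor of 1.75, so you should see a full peak, near those runs' 15% to 16%. The flask's concentration is less than Tuesday's and more than Thursday's, so I put its time between 1.50 min and 4.00 min.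

The forecast says 2.3 min and 16%, holding that “each substrate lost ultimately takes about two reagents”.

The flask gives 17.9% at 2.24 min, and the forecast's two values lie within the margins.

    substrate + reagent ⇌ mono adduct (K = 9.70 /M, k = 0.0230 /M/s)
    substrate + reagent → other mono adduct (k = 7.60 × 10⁻⁴ /M/s)
    reagent + mono adduct → double product (k = 0.0600 /M/s)
    reagent + other mono adduct → double product (k = 0.0690 /M/s)

At that time, the flask still holds 43.6% of its reagent. Now take the neighbour charged with 0.230 equiv. Its charge is less than the peak cost, a factor of 0.447 of it, so the same reckoning expects no full peak. Its highest mono adduct is 9.60%, less than the flask's, and at 30.0 min it still holds 87.0% of its substrate.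

The data come from a simulation from invented constants, and the scatter is random.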